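**Retrosynthetic overview**
- Only the two amide C–N bonds are disconnected: two molecules of caffeic acid (1), masked and activated in the flask by boric acid (2), acylate the two primary nitrogens of spermidine (3) in one pot.
- Order in the flask: catechol borate 4, then its acyloxyborole (mixed-anhydride) form 5, then the boron-masked bis-amide 6, then hydrolysis to the target 7.
- No ring of the target is built; both benzene rings arrive intact with 1. The only rings formed are the two temporary 1,3,2-benzodioxaborole rings, closed first and opened last.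
- Both E double bonds are carried unchanged from 1.

Assumption: the target has no stereocentre, so "single enantiomer" is read as the single (E,E) isomer drawn.

**Step 1**
Reactants: 1 caffeic acid; 2 boric acid; 3 spermidine
Product: 7 N(1),N(8)-bis(caffeoyl)spermidine, via caffeic acid catechol borate 4 (not isolated), via head-to-tail acyloxybenzodioxaborole dimer 5 (not isolated), via boron-masked bis-amide 6 (not isolated)
Conditions: 1 (2.05 equiv), B(OH)3 (2.05 equiv), tBuOAc, reflux, Dean–Stark, 3 h; then 3 (1.0 equiv, added at 60 °C over 1 h), reflux, Dean–Stark, 14 h, N2, dark; then MeOH/H2O, pH 3 (HCl), 25 °C, 1 h; C18 chromatography (H2O/MeCN)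
Reagents that add atoms: none
Why: Proposed new method: substrate-templated boron-mediated dehydrative amidation, in which B(OH)3 first closes a 2-hydroxy-1,3,2-benzodioxaborole ring on the catechol of 1 (4), azeotropic dehydration then joins the B–OH of one molecule to the CO2H of the next as a 2-acyloxy-1,3,2-benzodioxaborole mixed anhydride (5, the repeat linkage of a head-to-tail oligomer), and a primary NH2 of 3 binds the Lewis-acidic boron and takes the acyl group through a six-membered B–O–C(=O)···N–H transition state, releasing B–OH that is dehydrated again and reused; the acyclic secondary N(4) should be too hindered to enter this boron-bound tetrahedral intermediate at a competitive rate, the boron ring blocks phenol O-acylation, quinone formation and quinone-methide decarboxylation, the E alkenes of 1 are not touched and no stereocentre is created, and aqueous acid opens the borate rings of 6; the closest known reaction types are the aminolysis of catecholborane-derived 2-acyloxy-1,3,2-benzodioxaboroles and boric-acid- or catechol-borate-catalysed direct amidation under Dean–Stark conditions, which to my knowledge have not been run with the substrate's own catechol as the boron ligand or with an unprotected triamine as the nucleophile.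

**Compound list**
1 | caffeic acid, (E)-3-(3,4-dihydroxyphenyl)prop-2-enoic acid | O=C(O)/C=C/c1ccc(O)c(O)c1 | starting material
2 | boric acid | OB(O)O | starting material
3 | spermidine, N-(3-aminopropyl)butane-1,4-diamine | NCCCCNCCCN | starting material
4 | caffeic acid catechol borate, (E)-3-(2-hydroxy-1,3,2-benzodioxaborol-5-yl)prop-2-enoic acid | O=C(O)/C=C/c1ccc2OB(O)Oc2c1 | intermediate
5 | head-to-tail acyloxybenzodioxaborole dimer, (E)-3-[2-({(E)-3-(2-hydroxy-1,3,2-benzodioxaborol-5-yl)prop-2-enoyl}oxy)-1,3,2-benzodioxaborol-5-yl]prop-2-enoic acid, drawn as the simplest member of the oligomer family | O=C(O)/C=C/c1ccc2OB(OC(=O)/C=C/c3ccc4OB(O)Oc4c3)Oc2c1 | intermediate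
6 | boron-masked bis-amide, N(1),N(8)-bis[(E)-3-(2-hydroxy-1,3,2-benzodioxaborol-5-yl)prop-2-enoyl]spermidine | O=C(/C=C/c1ccc2OB(O)Oc2c1)NCCCCNCCCNC(=O)/C=C/c1ccc2OB(O)Oc2c1 | intermediate
7 | N(1),N(8)-bis(caffeoyl)spermidine, (E,E) isomer | O=C(/C=C/c1ccc(O)c(O)c1)NCCCCNCCCNC(=O)/C=C/c1ccc(O)c(O)c1 | target

**Totals**
Total step count: 1 (one pot, three intermediates that are not isolated).
Longest linear sequence: 1 step.

**Steps most likely to fail**
The route has one step, so its three weakest points are ranked, each with its own fallback.

1. Step 1, acyl transfer from boron (the proposed new step). The acyloxyborole linkages of 5 may form only partly, or 3 may tie the boron up as four-coordinate amine and spiroborate complexes, so that the mixture stalls as an ammonium carboxylate salt. Fallback (known chemistry, active-ester aminolysis): it sets out from 1 and comes back at 7. Compound 1 is treated with N-hydroxysuccinimide and DCC (THF, 0 °C to 25 °C) to give caffeic acid N-succinimidyl ester F1, isolated after filtration of the urea. F1 (2.0 equiv) is then added to 3 (1.0 equiv) in THF/DMF at 0 °C under N2; succinimidyl esters acylate the two primary nitrogens of spermidine in preference to N(4), giving 7.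

2. Step 1, site selectivity. If N(4) is also acylated, the tris-amide forms and is hard to separate. Fallback (N(4) blocked before coupling): it sets out from 3 and comes back at 7. Compound 3 with CF3CO2Et (2.0 equiv, MeOH, −78 °C to 0 °C) gives N(1),N(8)-bis(trifluoroacetyl)spermidine F2. Boc2O in the same flask gives N(4)-Boc-N(1),N(8)-bis(trifluoroacetyl)spermidine F3, and K2CO3 in MeOH/H2O gives N(4)-Boc-spermidine F4. Coupling with 1 (2.1 equiv; EDC·HCl, HOBt, DMF, 0 °C to 25 °C) gives N(4)-Boc-N(1),N(8)-bis(caffeoyl)spermidine F5, and HCl in dioxane removes the Boc group to give 7.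

3. Step 1, catechol masking and boron removal. Masking may be incomplete once the basic amine is present, which would allow o-quinone formation or O-acylation, and the bis-catechol product may be cross-linked by borate and hard to free and purify. Fallback (covalent O-protection instead of boron): it sets out from 1 and comes back at 7. Compound 1 with Ac2O/pyridine gives 3,4-di-O-acetylcaffeic acid F6. Coupling of F6 (2.1 equiv) with F4, made from 3 as in the second fallback (EDC·HCl, HOBt, CH2Cl2, 0 °C), gives N(4)-Boc-N(1),N(8)-bis(3,4-di-O-acetylcaffeoyl)spermidine F7. HCl in MeOH (25 °C) removes the four acetates and the Boc group in one operation to give 7.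

**Further compounds**
F1 | step 1 | caffeic acid N-succinimidyl ester, 2,5-dioxopyrrolidin-1-yl (E)-3-(3,4-dihydroxyphenyl)prop-2-enoate | O=C(ON1C(=O)CCC1=O)/C=C/c1ccc(O)c(O)c1
F2 | step 1 | N(1),N(8)-bis(trifluoroacetyl)spermidine | O=C(NCCCCNCCCNC(=O)C(F)(F)F)C(F)(F)F
F3 | step 1 | N(4)-Boc-N(1),N(8)-bis(trifluoroacetyl)spermidine | O=C(NCCCCN(CCCNC(=O)C(F)(F)F)C(=O)OC(C)(C)C)C(F)(F)F
F4 | step 1 | N(4)-Boc-spermidine, tert-butyl N-(4-aminobutyl)-N-(3-aminopropyl)carbamate | NCCCCN(CCCN)C(=O)OC(C)(C)C
F5 | step 1 | N(4)-Boc-N(1),N(8)-bis(caffeoyl)spermidine | O=C(/C=C/c1ccc(O)c(O)c1)NCCCCN(CCCNC(=O)/C=C/c1ccc(O)c(O)c1)C(=O)OC(C)(C)C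
F6 | step 1 | 3,4-di-O-acetylcaffeic acid, (E)-3-(3,4-diacetoxyphenyl)prop-2-enoic acid | CC(=O)Oc1ccc(/C=C/C(=O)O)cc1OC(C)=O
F7 | step 1 | N(4)-Boc-N(1),N(8)-bis(3,4-di-O-acetylcaffeoyl)spermidine | CC(=O)Oc1ccc(/C=C/C(=O)NCCCCN(CCCNC(=O)/C=C/c2ccc(OC(C)=O)c(OC(C)=O)c2)C(=O)OC(C)(C)C)cc1OC(C)=O
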